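**Retrosynthetic overview**
1. The route rests on the cross-ring 2-oxy-1,3-diene O–C3(=C2)–C4(=C5). Its C2=C3 bond lies in the five-membered ring (O, C3, C2, C1, C10) and its C4=C5 bond in the ten-membered carbocycle C1–C10. This array is what enyne metathesis leaves behind on a C3≡C4 alkynyl ether of the C10 tertiary alcohol.
2. Late adjustments (free C15–OH, C1 ketone from a protected carbinol) lead back to a bicyclic silyloxy diene. One tandem enyne/olefin metathesis then disconnects C2=C3 and C4=C5 together and opens both rings to a lactone dienyne.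
3. The dienyne is cut at C7–C8 into a β-alkynyloxy aldehyde and an enantiopure 3-(bromomethyl)butenolide. The forward steps are a zinc Barbier allylation and a Mitsunobu esterification with inversion at C8.
4. Aldehyde: C1, C8–C10 and C14 from (S)-citramalic acid, C3/C4 from trichloroethylene, C15 from formaldehyde, C2 from vinylmagnesium bromide. Butenolide: C5/C6 from 3-methylbut-2-enal, C7/C11/C13 from a propargyl silyl ether, C12 from CO.
5. Ring order: γ-lactone first (carbonylative lactonisation), then the dihydrofuran and the ten-membered ring in one flask; the furanone carbonyl comes last.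

Key step: step 19

Atom labels: C1 ketone, C2=C3, ring oxygen between C3 and C10, C4=C5 (C15 on C4), lactone C6–O–C12(=O)–C11(=C13)–C7, ester carbinol C8, C9, methyl C14 on C10.
Assumption: the C1 carbinol is a temporary stereocentre that step 21 erases; the (1R) epimer predicted for step 6 is drawn, and its epimer, if formed, is removed by chromatography at the diol stage.

**Step 1**
Reactants: 1 (S)-citramalic acid
Product: 2 2-[(4S)-2,2,4-trimethyl-5-oxo-1,3-dioxolan-4-yl]acetic acid
Conditions: Me2C(OMe)2, p-TsOH·H2O (cat.), CH2Cl2, rt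
Reagents that add atoms: 2,2-dimethoxypropane, COC(C)(C)OC
Why: Acid-catalysed acetalisation ties the α-hydroxy acid pair into a five-membered dioxolanone and leaves only the C8 carboxyl free, without touching the C10 stereocentre.

**Step 2**
Reactants: 2 2-[(4S)-2,2,4-trimethyl-5-oxo-1,3-dioxolan-4-yl]acetic acid
Product: 4 (3S)-3-hydroxy-3-methyloxolan-2-one, via hydroxyethyl dioxolanone 3 (not isolated)
Conditions: BH3·THF, THF, 0 °C → rt; MeOH quench; then p-TsOH (cat.), CH2Cl2, rt
Reagents that add atoms: none
Why: Chemoselective borane reduction of the free carboxylic acid, followed by acid-catalysed translactonisation driven by loss of acetone, sets C8 at the alcohol level and keeps C1 at the acyl level.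

**Step 3**
Reactants: 4 (3S)-3-hydroxy-3-methyloxolan-2-one
Product: 6 (3S)-2-methoxy-3-methyloxolan-3-ol (anomers), via lactol 5 (not isolated)
Conditions: i-Bu2AlH (2.2 equiv), CH2Cl2, −78 °C; aq potassium sodium tartrate; crude in MeOH, PPTS (cat.), rt
Reagents that add atoms: methanol, CO
Why: Partial lactone reduction stops at the lactol at low temperature, and Fischer-type acetalisation masks C1 as a base-stable methyl acetal, so that no carbonyl group and no migrating silyl group stands next to the tertiary hydroxyl in step 4.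

**Step 4**
Reactants: 6 (3S)-2-methoxy-3-methyloxolan-3-ol; 7 trichloroethylene
Product: 8 (3S)-3-[(E)-1,2-dichloroethenoxy]-2-methoxy-3-methyloxolane
Conditions: KH (2.2 equiv), THF, 0 °C; Cl2C=CHCl, −50 °C → rt
Reagents that add atoms: trichloroethylene, ClC=C(Cl)Cl
Why: The potassium alkoxide adds to dichloroacetylene formed in situ by dehydrochlorination (the standard dichlorovinyl ether entry to ynol ethers); anti addition gives the E ether, and the substrate offers no acidic C–H, carbonyl or silyl group to the base.

**Step 5**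
Reactants: 8 (3S)-3-[(E)-1,2-dichloroethenoxy]-2-methoxy-3-methyloxolane
Product: 9 (3S)-3-[(E)-1,2-dichloroethenoxy]-3-methyloxolan-2-ol
Conditions: 1 M aq HCl, THF, 40 °C
Reagents that add atoms: water, O
Why: In this acid-catalysed acetal hydrolysis the 2-methoxyoxolane ionises readily, whereas the dichlorovinyl ether is too electron-poor to be protonated under these conditions.

**Step 6**
Reactants: 9 (3S)-3-[(E)-1,2-dichloroethenoxy]-3-methyloxolan-2-ol; 10 vinylmagnesium bromide
Product: 11 (3S,4R)-3-[(E)-1,2-dichloroethenoxy]-3-methylhex-5-ene-1,4-diol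
Conditions: CH2=CHMgBr (3 equiv), THF, −20 °C → rt
Reagents that add atoms: vinylmagnesium bromide, C=C[Mg]Br
Why: The Grignard reagent adds to the open hydroxy-aldehyde form of the lactol; with the non-chelating dichlorovinyloxy group as polar substituent, the polar Felkin–Anh model predicts the anti (1R) carbinol, a temporary centre.

**Step 7**
Reactants: 11 (3S,4R)-3-[(E)-1,2-dichloroethenoxy]-3-methylhex-5-ene-1,4-diol
Product: 12 bis(triethylsilyl) ether of 11 (O1 and O8)
Conditions: Et3SiOTf (2.4 equiv), 2,6-lutidine, CH2Cl2, −78 → 0 °C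
Reagents that add atoms: triethylsilyl trifluoromethanesulfonate, CC[Si](CC)(CC)OS(=O)(=O)C(F)(F)F
Why: Silyl ether formation with the reactive triflate covers the primary C8 and the hindered secondary C1 hydroxyl only after the strongly basic step 4, so silyl migration to the C10 oxygen cannot occur.

**Step 8**
Reactants: 12 bis(triethylsilyl) ether of 11; 13 paraformaldehyde
Product: 16 tert-butyl{[3-({(3S,4R)-3-methyl-1,4-bis[(triethylsilyl)oxy]hex-5-en-3-yl}oxy)prop-2-yn-1-yl]oxy}diphenylsilane, via lithium alkoxyacetylide 14 (not isolated), via lithium propargylic alkoxide 15 (not isolated)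
Conditions: n-BuLi (2.4 equiv), THF, −78 → −40 °C; (CH2O)n, −78 °C → rt; t-BuPh2SiCl, imidazole, DMF, 0 °C → rt
Reagents that add atoms: formaldehyde (from paraformaldehyde), C=O; tert-butyl(chloro)diphenylsilane, CC(C)(C)[Si](Cl)(c1ccccc1)c1ccccc1
Why: Elimination and chlorine–lithium exchange of the dichlorovinyl ether give the lithium alkoxyacetylide; hydroxymethylation and in situ silylation avoid handling the acid-sensitive 3-alkoxypropargyl alcohol, and the bulky t-BuPh2Si group is chosen to outlast both later Et3Si cleavages.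

**Step 9**
Reactants: 16 ynol ether tris-silyl ether
Product: 17 (3S,4R)-3-{[3-(tert-butyldiphenylsilyloxy)prop-1-yn-1-yl]oxy}-3-methyl-4-(triethylsilyloxy)hex-5-en-1-ol
Conditions: n-Bu4NF (1.0 equiv), THF, −20 °C
Reagents that add atoms: none
Why: Under kinetically controlled fluoride desilylation the unhindered primary Et3Si ether reacts before the neopentyl-type secondary Et3Si ether and the t-BuPh2Si ether, and the acid-free medium spares the ynol ether.

**Step 10**
Reactants: 17 primary alcohol
Product: 18 (3S,4R)-3-{[3-(tert-butyldiphenylsilyloxy)prop-1-yn-1-yl]oxy}-3-methyl-4-(triethylsilyloxy)hex-5-enal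
Conditions: Dess–Martin periodinane, pyridine, CH2Cl2, 0 °C; used at once
Reagents that add atoms: none
Why: Pyridine-buffered Dess–Martin oxidation works close to neutrality, which avoids acid-induced hydration of the ynol ether and base-induced β-elimination of the alkynyloxy group.

**Step 11**
Reactants: 19 3-methylbut-2-enal; 20 tert-butyldimethyl(prop-2-yn-1-yloxy)silane
Product: 22 rac-1-[(tert-butyldimethylsilyl)oxy]-6-methylhept-5-en-2-yn-4-ol, via lithium acetylide 21 (not isolated)
Conditions: 20, n-BuLi, THF, −78 °C; then 19, −78 → 0 °C; H2O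
Reagents that add atoms: tert-butyldimethyl(prop-2-yn-1-yloxy)silane, C#CCO[Si](C)(C)C(C)(C)C
Why: 1,2-Addition of a lithium acetylide to an enal joins C6 to C7 and brings in C11 and C13 at the right oxidation level.

**Step 12**
Reactants: 22 racemic propargylic alcohol
Product: 23 1-[(tert-butyldimethylsilyl)oxy]-6-methylhept-5-en-2-yn-4-one
Conditions: MnO2, CH2Cl2, rt
Reagents that add atoms: none
Why: MnO2 oxidises the doubly activated (allylic and propargylic) alcohol selectively and provides the ketone for a reagent-controlled reduction.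

**Step 13**
Reactants: 23 enynone
Product: 24 (4R)-1-[(tert-butyldimethylsilyl)oxy]-6-methylhept-5-en-2-yn-4-ol
Conditions: (R)-Alpine-Borane (from (+)-α-pinene), neat, rt; then HOCH2CH2NH2, Et2O, 0 °C
Reagents that add atoms: none
Why: In the Midland reduction hydride passes from the pinanyl group through a boat-like six-membered transition state in which the slim alkynyl group sits next to the pinane methyl group, so this reagent should give the (R) carbinol that becomes C6.

**Step 14**
Reactants: 24 (4R)-propargylic alcohol
Product: 26 (2Z,4R)-1-[(tert-butyldimethylsilyl)oxy]-2-iodo-6-methylhepta-2,5-dien-4-ol, via cyclic vinylalanate 25 (not isolated)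
Conditions: NaAlH2(OCH2CH2OMe)2, THF, 0 °C → rt; then N-iodosuccinimide, −78 °C
Reagents that add atoms: N-iodosuccinimide, O=C1CCC(=O)N1I
Why: Hydroxyl-directed trans-hydroalumination places aluminium on C11 in a five-membered oxaaluminacycle, and iodinolysis with retention gives the Z vinyl iodide with iodine cis to C6, the geometry that lactonisation needs.

**Step 15**
Reactants: 26 (2Z,4R)-vinyl iodide; 27 carbon monoxide
Product: 28 (5R)-3-{[(tert-butyldimethylsilyl)oxy]methyl}-5-(2-methylprop-1-en-1-yl)furan-2(5H)-one
Conditions: Pd(PPh3)4 (5 mol%), CO (1 atm), i-Pr2NEt, THF, 40 °C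
Reagents that add atoms: carbon monoxide, [C-]#[O+]
Why: In this carbonylative lactonisation zerovalent palladium inserts into C11–I, CO inserts, and the cis C6 hydroxyl captures the acylpalladium to close the lactone ring; the hindered amine only scavenges HI, so the acidic C6–H is not exchanged.

**Step 16**
Reactants: 28 silyloxymethyl butenolide
Product: 29 (5R)-3-(bromomethyl)-5-(2-methylprop-1-en-1-yl)furan-2(5H)-one
Conditions: PPh3, Br2, CH2Cl2, 0 °C; then 28, 0 °C → rt
Reagents that add atoms: bromine (as Ph3PBr2), BrBr
Why: The silyl ether to bromide interchange with Ph3PBr2 (Appel-type oxyphosphonium activation, then SN2 at primary allylic C13) runs without base, so C6 keeps its configuration.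

**Step 17**
Reactants: 18 β-alkynyloxy aldehyde; 29 (5R)-bromomethylbutenolide
Product: 31 (1R,6R,7R,8S,10S)-8-hydroxy lactone dienyne, via allylzinc bromide 30 (not isolated)
Conditions: Zn dust, THF/sat. aq NH4Cl, 0 °C
Reagents that add atoms: (5R)-3-(bromomethyl)-5-(2-methylprop-1-en-1-yl)furan-2(5H)-one, O=C1O[C@H](C=C(C)C)C=C1CBr
Why: In this Barbier allylation the allylzinc reacts at C7 (SE2′) on the ring face anti to the C6 isobutenyl group, which sets the trans C6/C7 lactone; its ring-locked E-type geometry in a Zimmerman–Traxler chair places O8 anti to C6, giving the (8S) epimer that step 18 inverts, while the buffered aqueous phase keeps zinc salts from acting as Lewis acids on the ynol ether.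

**Step 18**
Reactants: 31 (8S)-alcohol; 32 3-methylbutanoic acid
Product: 33 (1R,6R,7R,8R,10S)-8-(3-methylbutanoyloxy) lactone dienyne (metathesis precursor)
Conditions: PPh3, DIAD, toluene, 0 °C; 32; then 31, 0 °C → rt
Reagents that add atoms: 3-methylbutanoic acid, CC(C)CC(=O)O
Why: In the Mitsunobu esterification, SN2 displacement of the C8 oxyphosphonium ion by isovalerate turns (8S) into the required (8R) and installs the ester in the same operation; pre-forming the betaine and adding the acid before 31 keeps free carboxylic acid away from the ynol ether.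

**Step 19**
Reactants: 33 lactone dienyne
Product: 34 (1R,4Z,6R,7R,8R,10S)-bicyclic 2-oxydiene (3,10-epoxygermacra-2,4,11(13)-trien-6,12-olide with 1-OSiEt3, 8-isovalerate and 15-OSiPh2t-Bu)
Conditions: second-generation Hoveyda–Grubbs catalyst RuCl2(H2IMes)(=CH-C6H4-2-O-i-Pr) (20 mol% in portions), CH2Cl2, 33 added by syringe pump to 0.5 mM final, 25–30 °C, Ar sparge, no ethylene
Reagents that add atoms: none
Why: Proposed new method: the catalyst should exchange onto the only monosubstituted alkene (the C2 vinyl group), the C2 alkylidene then adds across the polarised C3≡C4 bond so that C2 bonds to the oxygen-bearing C3, and opening of the ruthenacyclobutene closes the ring O–C3=C2–C1–C10 in the exo mode and leaves a vinylcarbene on C4. This carbene must then engage the C5 isobutenyl alkene within the same molecule, which makes C4=C5, closes the ten-membered carbocycle (and with it the nine-membered ring that runs through the ring oxygen) with both alkene carbons endocyclic, and passes Ru=CMe2 to the next C2 vinyl group with loss of 2-methylpropene. The closest known reaction types are ring-closing enyne metathesis of alkynyl ethers to cyclic 2-alkoxy-1,3-dienes and tandem dienyne metathesis to fused bicycles, whereas the tertiary-alkyl ynol ether, the medium ring and the trisubstituted terminating alkene are without precedent. No stereocentre is formed, and C4=C5 should be Z because an E alkene cannot be spanned between the trans-lactone and the dihydrofuran in a ring of this size. The step needs initiation at C2 rather than C5, which the slow-exchanging isobutenyl cap and the electron-poor 1,1-disubstituted C11=C13 secure, and it needs capture of the C4 carbene before a second substrate molecule methylenates it, which slow addition at sub-millimolar concentration without ethylene secures. The temperature stays at or below 30 °C because the tertiary-alkyl ynol ether is lost by retro-ene fragmentation on heating.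

**Step 20**
Reactants: 34 bicyclic 2-oxydiene
Product: 35 C1 allylic alcohol (15-OSiPh2t-Bu retained)
Conditions: HF·pyridine, excess pyridine, THF, 0 °C
Reagents that add atoms: none
Why: Under pyridine-buffered HF the Et3Si ether is cleaved far faster than the t-BuPh2Si ether, and the buffer protects the acid-labile dienol ether.

**Step 21**
Reactants: 35 C1 allylic alcohol
Product: 36 15-O-(tert-butyldiphenylsilyl) furanone
Conditions: Dess–Martin periodinane, pyridine, CH2Cl2, 0 °C
Reagents that add atoms: none
Why: Dess–Martin oxidation of the allylic C1 alcohol gives the vinylogous ester of the 3(2H)-furanone, which removes the temporary stereocentre and stabilises the enol ether.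

**Step 22**
Reactants: 36 silyl-protected furanone
Product: 37 target CNP0171896.1
Conditions: HF·pyridine, THF, 0 °C → rt (plastic vessel)
Reagents that add atoms: none
Why: Desilylation with a mildly acidic fluoride source avoids the alkoxide or basic fluoride that would add to the α-methylene lactone or cleave the ester.

**Compound list**
1 | (S)-citramalic acid | C[C@](O)(CC(=O)O)C(=O)O | starting material
2 | 2-[(4S)-2,2,4-trimethyl-5-oxo-1,3-dioxolan-4-yl]acetic acid | CC1(C)O[C@@](C)(CC(=O)O)C(=O)O1 | intermediate
3 | (5S)-5-(2-hydroxyethyl)-2,2,5-trimethyl-1,3-dioxolan-4-one | CC1(C)O[C@@](C)(CCO)C(=O)O1 | intermediate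
4 | (3S)-3-hydroxy-3-methyloxolan-2-one | C[C@]1(O)CCOC1=O | intermediate
5 | (3S)-3-methyloxolane-2,3-diol (lactol, anomers) | C[C@]1(O)CCOC1O | intermediate
6 | (3S)-2-methoxy-3-methyloxolan-3-ol (anomers) | C[C@]1(O)CCOC1OC | intermediate
7 | trichloroethylene | ClC=C(Cl)Cl | starting material
8 | (3S)-3-[(E)-1,2-dichloroethenoxy]-2-methoxy-3-methyloxolane | C[C@]1(O/C(Cl)=C\Cl)CCOC1OC | intermediate
9 | (3S)-3-[(E)-1,2-dichloroethenoxy]-3-methyloxolan-2-ol | C[C@]1(O/C(Cl)=C\Cl)CCOC1O | intermediate
10 | vinylmagnesium bromide | C=C[Mg]Br | starting material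
11 | (3S,4R)-3-[(E)-1,2-dichloroethenoxy]-3-methylhex-5-ene-1,4-diol | C[C@](O/C(Cl)=C\Cl)(CCO)[C@H](O)C=C | intermediate
12 | bis(triethylsilyl) ether of 11 | C[C@](O/C(Cl)=C\Cl)(CCO[Si](CC)(CC)CC)[C@H](O[Si](CC)(CC)CC)C=C | intermediate
13 | paraformaldehyde (reacts as formaldehyde) | C=O | starting material
14 | lithium alkoxyacetylide | C[C@](OC#C[Li])(CCO[Si](CC)(CC)CC)[C@H](O[Si](CC)(CC)CC)C=C | intermediate
15 | lithium propargylic alkoxide | C[C@](OC#CCO[Li])(CCO[Si](CC)(CC)CC)[C@H](O[Si](CC)(CC)CC)C=C | intermediate
16 | ynol ether with 15-OSiPh2t-Bu, 1-OSiEt3 and 8-OSiEt3 | C[C@](OC#CCO[Si](c1ccccc1)(c1ccccc1)C(C)(C)C)(CCO[Si](CC)(CC)CC)[C@H](O[Si](CC)(CC)CC)C=C | intermediate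
17 | (3S,4R)-3-{[3-(tert-butyldiphenylsilyloxy)prop-1-yn-1-yl]oxy}-3-methyl-4-(triethylsilyloxy)hex-5-en-1-ol | C[C@](OC#CCO[Si](c1ccccc1)(c1ccccc1)C(C)(C)C)(CCO)[C@H](O[Si](CC)(CC)CC)C=C | intermediate
18 | (3S,4R)-3-{[3-(tert-butyldiphenylsilyloxy)prop-1-yn-1-yl]oxy}-3-methyl-4-(triethylsilyloxy)hex-5-enal | C[C@](OC#CCO[Si](c1ccccc1)(c1ccccc1)C(C)(C)C)(CC=O)[C@H](O[Si](CC)(CC)CC)C=C | intermediate
19 | 3-methylbut-2-enal | CC(C)=CC=O | starting material
20 | tert-butyldimethyl(prop-2-yn-1-yloxy)silane | C#CCO[Si](C)(C)C(C)(C)C | starting material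
21 | lithium acetylide of 20 | [Li]C#CCO[Si](C)(C)C(C)(C)C | intermediate
22 | rac-1-[(tert-butyldimethylsilyl)oxy]-6-methylhept-5-en-2-yn-4-ol | OC(C=C(C)C)C#CCO[Si](C)(C)C(C)(C)C | intermediate
23 | 1-[(tert-butyldimethylsilyl)oxy]-6-methylhept-5-en-2-yn-4-one | O=C(C=C(C)C)C#CCO[Si](C)(C)C(C)(C)C | intermediate
24 | (4R)-1-[(tert-butyldimethylsilyl)oxy]-6-methylhept-5-en-2-yn-4-ol | O[C@H](C=C(C)C)C#CCO[Si](C)(C)C(C)(C)C | intermediate
25 | sodium cyclic vinylalanate (1,2-oxaaluminole) | [Na+].COCCO[Al-]1(OCCOC)O[C@H](C=C(C)C)C=C1CO[Si](C)(C)C(C)(C)C | intermediate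
26 | (2Z,4R)-1-[(tert-butyldimethylsilyl)oxy]-2-iodo-6-methylhepta-2,5-dien-4-ol | O[C@H](C=C(C)C)/C=C(\I)CO[Si](C)(C)C(C)(C)C | intermediate
27 | carbon monoxide | [C-]#[O+] | starting material
28 | (5R)-3-{[(tert-butyldimethylsilyl)oxy]methyl}-5-(2-methylprop-1-en-1-yl)furan-2(5H)-one | O=C1O[C@H](C=C(C)C)C=C1CO[Si](C)(C)C(C)(C)C | intermediate
29 | (5R)-3-(bromomethyl)-5-(2-methylprop-1-en-1-yl)furan-2(5H)-one | O=C1O[C@H](C=C(C)C)C=C1CBr | intermediate
30 | allylzinc bromide from 29 | O=C1O[C@H](C=C(C)C)C=C1C[Zn]Br | intermediate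
31 | (4R,5R)-4-[(1S,3S,4R)-3-{[3-(tert-butyldiphenylsilyloxy)prop-1-yn-1-yl]oxy}-1-hydroxy-3-methyl-4-(triethylsilyloxy)hex-5-en-1-yl]-3-methylidene-5-(2-methylprop-1-en-1-yl)oxolan-2-one | C=C1C(=O)O[C@H](C=C(C)C)[C@H]1[C@@H](O)C[C@](C)(OC#CCO[Si](c2ccccc2)(c2ccccc2)C(C)(C)C)[C@H](O[Si](CC)(CC)CC)C=C | intermediate
32 | 3-methylbutanoic acid | CC(C)CC(=O)O | starting material
33 | metathesis precursor: (8R)-3-methylbutanoate, C8-inverted ester of 31 | C=C1C(=O)O[C@H](C=C(C)C)[C@H]1[C@H](OC(=O)CC(C)C)C[C@](C)(OC#CCO[Si](c2ccccc2)(c2ccccc2)C(C)(C)C)[C@H](O[Si](CC)(CC)CC)C=C | intermediate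
34 | bicyclic 2-oxydiene with 1-OSiEt3 and 15-OSiPh2t-Bu | C=C1C(=O)O[C@@H]2/C=C(/CO[Si](c4ccccc4)(c4ccccc4)C(C)(C)C)C3=C[C@@H](O[Si](CC)(CC)CC)[C@](C)(C[C@@H](OC(=O)CC(C)C)[C@@H]12)O3 | intermediate
35 | C1 allylic alcohol | C=C1C(=O)O[C@@H]2/C=C(/CO[Si](c4ccccc4)(c4ccccc4)C(C)(C)C)C3=C[C@@H](O)[C@](C)(C[C@@H](OC(=O)CC(C)C)[C@@H]12)O3 | intermediate
36 | 15-O-(tert-butyldiphenylsilyl) furanone | C=C1C(=O)O[C@@H]2/C=C(/CO[Si](c4ccccc4)(c4ccccc4)C(C)(C)C)C3=CC(=O)[C@](C)(C[C@@H](OC(=O)CC(C)C)[C@@H]12)O3 | intermediate
37 | CNP0171896.1 (6R,7R,8R,10S,4Z) | C=C1C(=O)O[C@@H]2/C=C(/CO)C3=CC(=O)[C@](C)(C[C@@H](OC(=O)CC(C)C)[C@@H]12)O3 | target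

**Step count**
Total step count: 22.
Longest linear sequence: 16 (steps 1–10 and 17–22).

**Steps most likely to fail**

Step 19. The C4 vinylcarbene may be methylenated by the vinyl group of a second molecule. It may also fail to engage the trisubstituted alkene, so that the cascade stops after the first ring, or the ynol ether may fragment before it reacts.
The fallback sets out from 33 and returns at 34. It splits the cascade into two known reactions.
- Ring-closing enyne metathesis of 33 under ethylene (1 atm) with second-generation Grubbs catalyst RuCl2(H2IMes)(PCy3)(=CHPh) in CH2Cl2 at room temperature is the established reaction of alkynyl ethers. It would give the monocyclic dienyl dihydrofuran triene F1, in which C4 carries a methylene group.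
- F1 no longer holds a heat-sensitive ynol ether. An ordinary ring-closing diene metathesis between C4=CH2 and the isobutenyl group can therefore be forced in toluene at 80 °C and high dilution, giving 34.

Step 18. The crowded C8 oxyphosphonium ion may eliminate towards C9 or be acylated with retention, and free acid may add to the ynol ether.
The fallback sets out from 31 and returns at 33. It is an acid-free inversion in two stages.
- Chloromethanesulfonyl chloride and pyridine in CH2Cl2 at 0 °C give the (8S)-chloromethanesulfonate F2.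
- CsO2CCH2CHMe2 and 18-crown-6 in toluene at 25–40 °C displace the sulfonate by SN2 to give 33.

Step 17. Aldehyde 18 may lose the alkynyloxy group by β-elimination. The ynol ether may be hydrated in the aqueous ammonium chloride, or zinc salts may promote its addition to the aldehyde carbonyl.
The fallback sets out from 29 (with 18) and returns at 31. It is a salt-free allylboration.
- Borylation of 29 with B2pin2 and Pd2(dba)3 (cat.) in toluene gives the butenolide allylboronate F3.
- F3 should add to 18 in toluene at room temperature without water, base or Lewis acid, through the same chair transition state, and gives 31 after a neutral aqueous work-up.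

**Further compounds**
F1 | step 19 | monocyclic dienyl dihydrofuran triene (C4=CH2, isobutenyl intact) | C=C1C(=O)O[C@H](C=C(C)C)[C@H]1[C@H](OC(=O)CC(C)C)C[C@]2(C)OC(C(=C)CO[Si](c3ccccc3)(c3ccccc3)C(C)(C)C)=C[C@H]2O[Si](CC)(CC)CC
F2 | step 18 | (8S)-chloromethanesulfonate of 31 | C=C1C(=O)O[C@H](C=C(C)C)[C@H]1[C@@H](OS(=O)(=O)CCl)C[C@](C)(OC#CCO[Si](c2ccccc2)(c2ccccc2)C(C)(C)C)[C@H](O[Si](CC)(CC)CC)C=C
F3 | step 17 | (5R)-5-(2-methylprop-1-en-1-yl)-3-[(4,4,5,5-tetramethyl-1,3,2-dioxaborolan-2-yl)methyl]furan-2(5H)-one | O=C1O[C@H](C=C(C)C)C=C1CB2OC(C)(C)C(C)(C)O2
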